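**Plan**

1. Retrosynthesis: with the silyl and mesyl groups removed last, both C–O bonds of the oxolane (O1–C2 and O1–C5) are cut. This gives a twofold-symmetric 1,4-diaryl-2,3-bis(silyloxymethyl)butane-1,4-diol, held as its seven-membered cyclic sulfate, and acetate as the donor of O1.
2. The open chain is then cut at the two aryl-carbinol C–C bonds (ring bonds C2–C3 and C4–C5) into two molecules of O-mesylvanillin and a succinyl bis(oxazolidinone), itself made from succinyl chloride and two molecules of the auxiliary.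
3. Forward: the succinate core is loaded with two auxiliary units, both aryl carbinol arms are joined in one two-directional aldol step, the imides are reduced, the primary alcohols silylated and the diol tied into the cyclic sulfate. The oxolane, the only ring formed, is closed last before deprotection.
4. Enabling feature: O1 lies between C2 and C5, two benzylic carbons of the same (S) configuration that are exchanged by the twofold axis through O1 and the midpoint of C3–C4. One oxygen can therefore be attached to both by two backside displacements once the aryl rings are made electron-poor by O-mesylation.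
5. Stereochemistry: the (R)-4-benzyloxazolidinone auxiliaries fix C3, C4 and both carbinol carbons in the aldol step (syn in each half). C2 and C5 reach their final configuration by inversion in the ring closure.

Key step: step 7

Assumption: the target is read through its SMILES as the (2S,3S,4S,5S)-oxolane; vanillin, succinyl chloride, (R)-4-benzyl-1,3-oxazolidin-2-one and CsOAc are taken as the purchased materials.

Abbreviations: Ar = 3-methoxy-4-(methylsulfonyloxy)phenyl; Xc = (4R)-4-benzyl-2-oxo-1,3-oxazolidin-3-yl; TBDPS = tert-butyldiphenylsilyl.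

**Route**

Step 1
Reactants: 1 vanillin (4-hydroxy-3-methoxybenzaldehyde)
Product: 2 4-formyl-2-methoxyphenyl methanesulfonate (ArCHO)
Conditions: MsCl, Et3N, CH2Cl2, 0 °C to rt
Reagents that add atoms: methanesulfonyl chloride, CS(=O)(=O)Cl
Why: O-sulfonylation of the phenol is fast and leaves the aldehyde untouched, and the mesyloxy group makes the ring electron-poor for all later benzylic chemistry.

Step 2
Reactants: 3 (R)-4-benzyl-1,3-oxazolidin-2-one (2.1 equiv); 4 succinyl chloride (butanedioyl dichloride)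
Product: 5 1,4-bis(Xc)butane-1,4-dione
Conditions: 3 (2.1 equiv), n-BuLi (2.1 equiv), THF, −78 °C; then 4 (1.0 equiv), −78 to 0 °C
Reagents that add atoms: none
Why: Each acid chloride end of 4 acylates one molecule of lithiated 3 at nitrogen (N-acylation of an oxazolidinone), so two auxiliary units are taken up per succinyl unit and the twofold-symmetric bis-imide forms without touching the auxiliary stereocentre.

Step 3
Reactants: 5 1,4-bis(Xc)butane-1,4-dione; 2 4-formyl-2-methoxyphenyl methanesulfonate (2.5 equiv)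
Product: 7 (2R,3R)-1,4-bis(Xc)-2,3-bis[(R)-hydroxy(Ar)methyl]butane-1,4-dione, via bis(dibutylboron) enolate 6 (not isolated)
Conditions: Bu2BOTf (2.4 equiv), i-Pr2NEt (2.8 equiv), CH2Cl2, 0 °C; 2, −78 to 0 °C; then H2O2, pH 7 buffer, MeOH, 0 °C
Reagents that add atoms: none
Why: In this two-directional Evans syn-aldol addition each (Z)-boron enolate should add to the aldehyde through a closed chair transition state on the face turned away from the benzyl group of its own auxiliary, so both halves become syn adducts of the same absolute sense, which sets the two carbinol carbons (R) and the two chain carbons (R,R).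

Step 4
Reactants: 7 (2R,3R)-1,4-bis(Xc)-2,3-bis[(R)-hydroxy(Ar)methyl]butane-1,4-dione
Product: 8 (1R,2S,3S,4R)-1,4-di(Ar)-2,3-bis(hydroxymethyl)butane-1,4-diol
Conditions: LiBH4, THF, 0 °C to rt
Reagents that add atoms: none
Why: Reductive cleavage of N-acyl oxazolidinones by LiBH4 should give the two primary alcohols and return the auxiliary, with the aryl mesylates and all four stereocentres untouched.

Step 5
Reactants: 8 (1R,2S,3S,4R)-1,4-di(Ar)-2,3-bis(hydroxymethyl)butane-1,4-diol
Product: 9 (1R,2S,3S,4R)-1,4-di(Ar)-2,3-bis(TBDPS-oxymethyl)butane-1,4-diol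
Conditions: TBDPSCl (2.2 equiv), imidazole, DMF, 0 °C to rt
Reagents that add atoms: tert-butyl(chloro)diphenylsilane, CC(C)(C)[Si](Cl)(c1ccccc1)c1ccccc1
Why: Silyl ether formation with the bulky chlorosilane is selective for the two primary hydroxyls over the hindered benzylic ones, and the crowded, weakly basic silyl ether oxygens are poor internal nucleophiles in the later substitution.

Step 6
Reactants: 9 (1R,2S,3S,4R)-1,4-di(Ar)-2,3-bis(TBDPS-oxymethyl)butane-1,4-diol
Product: 11 (4R,5S,6S,7R)-4,7-di(Ar)-5,6-bis(TBDPS-oxymethyl)-1,3,2-dioxathiepane 2,2-dioxide, via cyclic sulfite 10 (not isolated)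
Conditions: SOCl2, Et3N, CH2Cl2, 0 °C; then RuCl3·xH2O (cat.), NaIO4, MeCN/H2O, 0 °C
Reagents that add atoms: thionyl chloride, O=S(Cl)Cl; sodium periodate, [Na+].[O-]I(=O)(=O)=O
Why: Cyclic sulfite formation followed by RuO4-catalysed oxidation is the standard two-stage cyclic sulfate synthesis; only O–S bonds are made, so both carbinol configurations are kept, and the all-trans substituent pattern suits the seven-membered ring.

Step 7
Reactants: 11 (4R,5S,6S,7R)-4,7-di(Ar)-5,6-bis(TBDPS-oxymethyl)-1,3,2-dioxathiepane 2,2-dioxide; 12 cesium acetate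
Product: 15 (2S,3S,4S,5S)-2,5-di(Ar)-3,4-bis(TBDPS-oxymethyl)oxolane, via acetoxy sulfate 13 (not isolated), via hydroxy sulfate 14 (not isolated)
Conditions: CsOAc (1.5 equiv), DMF, 50 °C; then MeOH, K2CO3, 50 °C (same flask)
Reagents that add atoms: none
Why: Acetate attacks one benzylic carbon of the cyclic sulfate from the side opposite the leaving oxygen (bimolecular substitution with C–O cleavage, the usual carboxylate opening of cyclic sulfates), and because the other benzylic oxygen is left as a sulfate monoester anion that does not accept a second external nucleophile, exactly one foreign oxygen enters. Methanolysis of the acetate then frees an alkoxide on that carbon, which displaces the sulfate at the second benzylic carbon from the back (intramolecular Williamson etherification with a sulfate leaving group, the reaction type by which sugar 6-sulfates give 3,6-anhydro rings in alkali), forming O1–C5 after O1–C2. The oxolane is thereby closed in a 5-exo-tet mode. Both new ring stereocentres are controlled by the (R) carbinol configurations fixed in step 3: each is inverted once to (S), which places every aryl group cis to its neighbouring silyloxymethyl arm while C3 and C4 are untouched. The step needs substitution to win over ionisation and elimination and needs a single acetoxylation; the para-mesyloxy groups remove the electron push that would let the benzylic C–O bonds ionise, the sulfate tether limits the external nucleophile to one entry, and the bulky TBDPS ethers keep the primary oxygens from taking part.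

Step 8
Reactants: 15 (2S,3S,4S,5S)-2,5-di(Ar)-3,4-bis(TBDPS-oxymethyl)oxolane
Product: 16 [(2S,3S,4S,5S)-2,5-di(Ar)oxolane-3,4-diyl]dimethanol
Conditions: Bu4NF, AcOH, THF, rt
Reagents that add atoms: none
Why: Fluoride-mediated desilylation should cleave both primary silyl ethers, while the acetic acid buffer keeps the medium from attacking the aryl mesylates or the benzylic ether carbons.

Step 9
Reactants: 16 [(2S,3S,4S,5S)-2,5-di(Ar)oxolane-3,4-diyl]dimethanol
Product: 17 [(2S,3S,4S,5S)-2,5-bis(4-hydroxy-3-methoxyphenyl)oxolane-3,4-diyl]dimethanol (target)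
Conditions: KOH, MeOH/H2O, 60 °C, under argon; then aq. HCl to pH 6
Reagents that add atoms: none
Why: Sulfonate ester hydrolysis by hydroxide attack at sulfur should free both phenols without touching the oxolane or its four stereocentres at this temperature, and mild acidification gives the neutral target.

**Compound list**

1 | vanillin (4-hydroxy-3-methoxybenzaldehyde) | COc1cc(C=O)ccc1O | starting material
2 | 4-formyl-2-methoxyphenyl methanesulfonate | COc1cc(C=O)ccc1OS(C)(=O)=O | intermediate
3 | (4R)-4-benzyl-1,3-oxazolidin-2-one | O=C1N[C@H](Cc2ccccc2)CO1 | starting material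
4 | succinyl chloride (butanedioyl dichloride) | O=C(Cl)CCC(=O)Cl | starting material
5 | 1,4-bis[(4R)-4-benzyl-2-oxo-1,3-oxazolidin-3-yl]butane-1,4-dione | O=C(CCC(=O)N1[C@H](Cc2ccccc2)COC1=O)N1[C@H](Cc2ccccc2)COC1=O | intermediate
6 | (1Z,3Z)-1,4-bis[(4R)-4-benzyl-2-oxo-1,3-oxazolidin-3-yl]-1,4-bis(dibutylboranyloxy)buta-1,3-diene | CCCCB(CCCC)O/C(N1[C@H](Cc2ccccc2)COC1=O)=C\C=C(/OB(CCCC)CCCC)N1[C@H](Cc2ccccc2)COC1=O | intermediate (not isolated)
7 | (2R,3R)-1,4-bis[(4R)-4-benzyl-2-oxo-1,3-oxazolidin-3-yl]-2,3-bis{(R)-hydroxy[3-methoxy-4-(methylsulfonyloxy)phenyl]methyl}butane-1,4-dione | COc1cc(ccc1OS(C)(=O)=O)[C@H](O)[C@H](C(=O)N1[C@H](Cc2ccccc2)COC1=O)[C@@H](C(=O)N1[C@H](Cc2ccccc2)COC1=O)[C@@H](O)c1ccc(OS(C)(=O)=O)c(OC)c1 | intermediate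
8 | (1R,2S,3S,4R)-2,3-bis(hydroxymethyl)-1,4-bis[3-methoxy-4-(methylsulfonyloxy)phenyl]butane-1,4-diol | COc1cc(ccc1OS(C)(=O)=O)[C@H](O)[C@H](CO)[C@@H](CO)[C@@H](O)c1ccc(OS(C)(=O)=O)c(OC)c1 | intermediate
9 | (1R,2S,3S,4R)-2,3-bis{[tert-butyl(diphenyl)silyl]oxymethyl}-1,4-bis[3-methoxy-4-(methylsulfonyloxy)phenyl]butane-1,4-diol | COc1cc(ccc1OS(C)(=O)=O)[C@H](O)[C@H](CO[Si](c1ccccc1)(c1ccccc1)C(C)(C)C)[C@@H](CO[Si](c1ccccc1)(c1ccccc1)C(C)(C)C)[C@@H](O)c1ccc(OS(C)(=O)=O)c(OC)c1 | intermediate
10 | (4R,5S,6S,7R)-5,6-bis{[tert-butyl(diphenyl)silyl]oxymethyl}-4,7-bis[3-methoxy-4-(methylsulfonyloxy)phenyl]-1,3,2-dioxathiepane 2-oxide | COc1cc(ccc1OS(C)(=O)=O)[C@@H]1OS(=O)O[C@@H](c2ccc(OS(C)(=O)=O)c(OC)c2)[C@H](CO[Si](c2ccccc2)(c2ccccc2)C(C)(C)C)[C@H]1CO[Si](c1ccccc1)(c1ccccc1)C(C)(C)C | intermediate (not isolated)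
11 | (4R,5S,6S,7R)-5,6-bis{[tert-butyl(diphenyl)silyl]oxymethyl}-4,7-bis[3-methoxy-4-(methylsulfonyloxy)phenyl]-1,3,2-dioxathiepane 2,2-dioxide | COc1cc(ccc1OS(C)(=O)=O)[C@@H]1OS(=O)(=O)O[C@@H](c2ccc(OS(C)(=O)=O)c(OC)c2)[C@H](CO[Si](c2ccccc2)(c2ccccc2)C(C)(C)C)[C@H]1CO[Si](c1ccccc1)(c1ccccc1)C(C)(C)C | intermediate
12 | cesium acetate | CC(=O)[O-].[Cs+] | starting material
13 | cesium (1R,2S,3S,4S)-4-acetoxy-2,3-bis{[tert-butyl(diphenyl)silyl]oxymethyl}-1,4-bis[3-methoxy-4-(methylsulfonyloxy)phenyl]butyl sulfate | COc1cc(ccc1OS(C)(=O)=O)[C@@H](OC(C)=O)[C@H](CO[Si](c1ccccc1)(c1ccccc1)C(C)(C)C)[C@@H](CO[Si](c1ccccc1)(c1ccccc1)C(C)(C)C)[C@@H](OS(=O)(=O)[O-])c1ccc(OS(C)(=O)=O)c(OC)c1.[Cs+] | intermediate (not isolated)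
14 | cesium (1R,2S,3S,4S)-2,3-bis{[tert-butyl(diphenyl)silyl]oxymethyl}-4-hydroxy-1,4-bis[3-methoxy-4-(methylsulfonyloxy)phenyl]butyl sulfate | COc1cc(ccc1OS(C)(=O)=O)[C@@H](O)[C@H](CO[Si](c1ccccc1)(c1ccccc1)C(C)(C)C)[C@@H](CO[Si](c1ccccc1)(c1ccccc1)C(C)(C)C)[C@@H](OS(=O)(=O)[O-])c1ccc(OS(C)(=O)=O)c(OC)c1.[Cs+] | intermediate (not isolated)
15 | (2S,3S,4S,5S)-3,4-bis{[tert-butyl(diphenyl)silyl]oxymethyl}-2,5-bis[3-methoxy-4-(methylsulfonyloxy)phenyl]oxolane | COc1cc(ccc1OS(C)(=O)=O)[C@H]1O[C@H](c2ccc(OS(C)(=O)=O)c(OC)c2)[C@H](CO[Si](c2ccccc2)(c2ccccc2)C(C)(C)C)[C@H]1CO[Si](c1ccccc1)(c1ccccc1)C(C)(C)C | intermediate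
16 | [(2S,3S,4S,5S)-2,5-bis[3-methoxy-4-(methylsulfonyloxy)phenyl]oxolane-3,4-diyl]dimethanol | COc1cc(ccc1OS(C)(=O)=O)[C@H]1O[C@H](c2ccc(OS(C)(=O)=O)c(OC)c2)[C@H](CO)[C@H]1CO | intermediate
17 | [(2S,3S,4S,5S)-2,5-bis(4-hydroxy-3-methoxyphenyl)oxolane-3,4-diyl]dimethanol | COc1cc([C@H]2O[C@H](c3ccc(O)c(OC)c3)[C@H](CO)[C@H]2CO)ccc1O | target

**Step count and risks**

Total steps: 9. Longest linear sequence: 8 steps (steps 2 to 9; step 1 is a one-step side branch).

Step 7 (ring closure). What may go wrong: the freed alkoxide may displace the sulfate monoester too slowly, so that elimination toward the styrene or slow methanolysis of an aryl mesylate, followed by ionisation at the benzylic carbon, takes over. Fallback, from 11 back to 15: the cyclic sulfate 11 is opened with cesium benzoate in DMF to the benzoyloxy sulfate F1. Its sulfate monoester is hydrolysed with catalytic H2SO4 and a little water in THF, which cleaves the S–O bond and keeps the configuration, to give the hydroxy benzoate F2. Mesylation (MsCl, Et3N, −20 °C) gives the benzoyloxy mesylate F3, and K2CO3 in MeOH then removes the benzoate and closes the ring on the much better leaving group to give 15.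

Step 3 (double aldol). What may go wrong: enolisation of the second imide may be incomplete, or the first aldolate may lactonise onto the distal imide with loss of its auxiliary before the second addition. Lactonisation that sets in only after the second addition would be tolerable, since LiBH4 in step 4 reduces lactone and imide carbonyls alike to the same tetraol 8. Fallback, from 2 back to 8: aldehyde 2 is homologated with ethyl diazoacetate and catalytic SnCl2 (Roskamp reaction) to the β-keto ester F4. Its sodium enolate is coupled with I2 to the diaroylsuccinate F5. Transfer hydrogenation with RuCl[(R,R)-TsDPEN](p-cymene) in HCO2H/Et3N under dynamic kinetic resolution should set both carbinols (R) by catalyst control, but the syn relationship to the epimerising chain carbons is not assured and would have to be found by screening. The syn,syn isomer would be collected by crystallisation as the diaryl-exo, cis-fused bislactone F6, and LiBH4 reduces F6 to tetraol 8.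

Step 6 (cyclic sulfate). What may go wrong: the second hydroxyl may displace the benzylic chlorosulfite internally (premature oxolane formation with a single inversion), chloride may substitute at the benzylic carbon, or RuO4 may over-oxidise the methoxyarenes. Fallback, from 9 back to 15: diol 9 is converted with MsCl/Et3N at −20 °C into the bis-mesylate F7. This is treated with one equivalent of CsOAc and 18-crown-6 in toluene to give the acetoxy mesylate F8 and, in the same flask, with K2CO3/MeOH to close the ring to 15. Mono-acetoxylation is then only statistically controlled, and unreacted F7 is recycled.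

Further compounds
F1 | step 7 | cesium (1R,2S,3S,4S)-4-(benzoyloxy)-2,3-bis{[tert-butyl(diphenyl)silyl]oxymethyl}-1,4-bis[3-methoxy-4-(methylsulfonyloxy)phenyl]butyl sulfate | COc1cc(ccc1OS(C)(=O)=O)[C@@H](OC(=O)c1ccccc1)[C@H](CO[Si](c1ccccc1)(c1ccccc1)C(C)(C)C)[C@@H](CO[Si](c1ccccc1)(c1ccccc1)C(C)(C)C)[C@@H](OS(=O)(=O)[O-])c1ccc(OS(C)(=O)=O)c(OC)c1.[Cs+]
F2 | step 7 | (1S,2S,3S,4R)-2,3-bis{[tert-butyl(diphenyl)silyl]oxymethyl}-4-hydroxy-1,4-bis[3-methoxy-4-(methylsulfonyloxy)phenyl]butyl benzoate | COc1cc(ccc1OS(C)(=O)=O)[C@@H](OC(=O)c1ccccc1)[C@H](CO[Si](c1ccccc1)(c1ccccc1)C(C)(C)C)[C@@H](CO[Si](c1ccccc1)(c1ccccc1)C(C)(C)C)[C@@H](O)c1ccc(OS(C)(=O)=O)c(OC)c1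
F3 | step 7 | (1S,2S,3S,4R)-2,3-bis{[tert-butyl(diphenyl)silyl]oxymethyl}-1,4-bis[3-methoxy-4-(methylsulfonyloxy)phenyl]-4-(methylsulfonyloxy)butyl benzoate | COc1cc(ccc1OS(C)(=O)=O)[C@@H](OC(=O)c1ccccc1)[C@H](CO[Si](c1ccccc1)(c1ccccc1)C(C)(C)C)[C@@H](CO[Si](c1ccccc1)(c1ccccc1)C(C)(C)C)[C@@H](OS(C)(=O)=O)c1ccc(OS(C)(=O)=O)c(OC)c1
F4 | step 3 | ethyl 3-[3-methoxy-4-(methylsulfonyloxy)phenyl]-3-oxopropanoate | CCOC(=O)CC(=O)c1ccc(OS(C)(=O)=O)c(OC)c1
F5 | step 3 | diethyl 2,3-bis[3-methoxy-4-(methylsulfonyloxy)benzoyl]butanedioate (interconverting stereoisomers, no fixed configuration) | CCOC(=O)C(C(=O)c1ccc(OS(C)(=O)=O)c(OC)c1)C(C(=O)OCC)C(=O)c1ccc(OS(C)(=O)=O)c(OC)c1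
F6 | step 3 | (1R,2R,5R,6R)-2,6-bis[3-methoxy-4-(methylsulfonyloxy)phenyl]-3,7-dioxabicyclo[3.3.0]octane-4,8-dione | COc1cc(ccc1OS(C)(=O)=O)[C@@H]1OC(=O)[C@@H]2[C@H]1C(=O)O[C@H]2c1ccc(OS(C)(=O)=O)c(OC)c1
F7 | step 6 | (1R,2S,3S,4R)-2,3-bis{[tert-butyl(diphenyl)silyl]oxymethyl}-1,4-bis[3-methoxy-4-(methylsulfonyloxy)phenyl]butane-1,4-diyl dimethanesulfonate | COc1cc(ccc1OS(C)(=O)=O)[C@H](OS(C)(=O)=O)[C@H](CO[Si](c1ccccc1)(c1ccccc1)C(C)(C)C)[C@@H](CO[Si](c1ccccc1)(c1ccccc1)C(C)(C)C)[C@@H](OS(C)(=O)=O)c1ccc(OS(C)(=O)=O)c(OC)c1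
F8 | step 6 | (1S,2S,3S,4R)-2,3-bis{[tert-butyl(diphenyl)silyl]oxymethyl}-1,4-bis[3-methoxy-4-(methylsulfonyloxy)phenyl]-4-(methylsulfonyloxy)butyl acetate | COc1cc(ccc1OS(C)(=O)=O)[C@@H](OC(C)=O)[C@H](CO[Si](c1ccccc1)(c1ccccc1)C(C)(C)C)[C@@H](CO[Si](c1ccccc1)(c1ccccc1)C(C)(C)C)[C@@H](OS(C)(=O)=O)c1ccc(OS(C)(=O)=O)c(OC)c1
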